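**Retrosynthetic overview**
1. Last bond formed: the feruloyl Cα=Cβ bond, by Knoevenagel–Doebner condensation (aldol-type addition, dehydration, decarboxylation) of vanillin 12 with malonate half-ester 11.
2. 11 comes from (R)-chromenylmethanol 9 and Meldrum's acid 10; no protecting groups are needed.
3. The 2H-pyran ring is the only ring built (both benzene rings are bought); it is closed by ring-closing metathesis of diene 8.
4. The quaternary (R) centre of 8 is set by palladium-catalysed dynamic kinetic asymmetric etherification of phenol 6 with racemic isoprene monoepoxide 7.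
5. 6 comes from acetovanillone 1 by O-allylation, Claisen rearrangement and alkene isomerisation.

Assumption: in step 4 the (S,S)-ligand is taken to give the (R)-ether by analogy with related vinyl-epoxide openings; the sense is confirmed on the first batch (chiral HPLC and rotation of 9), and the equally available mirror-image ligand is used if it proves opposite.

The target's stereocentre (chromene C2) is (R): priorities are ring O > CH2O > C3 > CH3.

**Step 1**
Reactants: 1 acetovanillone [1-(4-hydroxy-3-methoxyphenyl)ethan-1-one]; 2 allyl bromide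
Product: 3 1-[3-methoxy-4-(prop-2-en-1-yloxy)phenyl]ethan-1-one
Conditions: allyl bromide (1.2 equiv), K2CO3 (1.5 equiv), acetone, reflux
Reagents that add atoms: allyl bromide (compound 2), C=CCBr
Why: Williamson ether synthesis, in which the acidic phenol (pKa about 8) is deprotonated by carbonate and alkylated on oxygen by the primary allylic bromide; no stereocentre is formed.

**Step 2**
Reactants: 3 1-[3-methoxy-4-(prop-2-en-1-yloxy)phenyl]ethan-1-one
Product: 5 1-[4-hydroxy-3-methoxy-5-(prop-2-en-1-yl)phenyl]ethan-1-one, via ortho-allyl cyclohexadienone 4 (not isolated)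
Conditions: N,N-diethylaniline, 200 °C, N2
Reagents that add atoms: none
Why: Aromatic Claisen rearrangement ([3,3]-sigmatropic shift) delivers the allyl group to the only free ortho position, and dienone 4 re-aromatises by tautomerisation, so its transient stereocentre is lost.

**Step 3**
Reactants: 5 1-[4-hydroxy-3-methoxy-5-(prop-2-en-1-yl)phenyl]ethan-1-one
Product: 6 1-{4-hydroxy-3-methoxy-5-[(E)-prop-1-en-1-yl]phenyl}ethan-1-one
Conditions: RuClH(CO)(PPh3)3 (2 mol %), toluene, 80 °C
Reagents that add atoms: none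
Why: Ruthenium hydride-catalysed olefin isomerisation (hydrometalation then β-hydride elimination) moves the double bond into conjugation with the arene, mainly as the E isomer, and the geometry is irrelevant because this CH–CH3 terminus leaves as propene in step 5.

**Step 4**
Reactants: 6 1-{4-hydroxy-3-methoxy-5-[(E)-prop-1-en-1-yl]phenyl}ethan-1-one; 7 racemic isoprene monoepoxide (2-methyl-2-vinyloxirane)
Product: 8 1-{4-{[(2R)-1-hydroxy-2-methylbut-3-en-2-yl]oxy}-3-methoxy-5-[(E)-prop-1-en-1-yl]phenyl}ethan-1-one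
Conditions: 7 (1.3 equiv), Pd2(dba)3·CHCl3 (1.5 mol %), (S,S)-DACH-phenyl Trost ligand {N,N'-[(1S,2S)-cyclohexane-1,2-diyl]bis[2-(diphenylphosphanyl)benzamide]} (4.5 mol %), CH2Cl2, 0 °C to rt, stopped at full conversion
Reagents that add atoms: isoprene monoepoxide (compound 7), CC1(C=C)CO1
Why: Trost dynamic kinetic asymmetric allylic etherification (Tsuji–Trost type), in which both enantiomers of 7 ionise to a π-allylpalladium alkoxide that equilibrates by π–σ–π interconversion faster than it is captured, the alkoxide deprotonates the phenol and directs the phenoxide to the tertiary terminus, and the chiral ligand pocket selects the face that gives the (R) quaternary aryl ether.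

**Step 5**
Reactants: 8 1-{4-{[(2R)-1-hydroxy-2-methylbut-3-en-2-yl]oxy}-3-methoxy-5-[(E)-prop-1-en-1-yl]phenyl}ethan-1-one
Product: 9 1-[(2R)-2-(hydroxymethyl)-8-methoxy-2-methyl-2H-chromen-6-yl]ethan-1-one
Conditions: second-generation Grubbs catalyst RuCl2(=CHPh)(PCy3)(H2IMes) (5 mol %), CH2Cl2 (0.01 M), 40 °C, Ar, shielded from light
Reagents that add atoms: none
Why: Ring-closing metathesis between the vinyl and propenyl groups forms the six-membered 2H-chromene ring with irreversible loss of propene, and because no bond to the quaternary carbon is broken its (R) configuration is retained.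

**Step 6**
Reactants: 9 1-[(2R)-2-(hydroxymethyl)-8-methoxy-2-methyl-2H-chromen-6-yl]ethan-1-one; 10 Meldrum's acid (2,2-dimethyl-1,3-dioxane-4,6-dione)
Product: 11 3-{[(2R)-6-acetyl-8-methoxy-2-methyl-2H-chromen-2-yl]methoxy}-3-oxopropanoic acid
Conditions: Meldrum's acid (1.2 equiv), toluene, 95 °C, 4 h
Reagents that add atoms: Meldrum's acid (compound 10), CC1(C)OC(=O)CC(=O)O1
Why: Acylation of the primary alcohol by thermal ring-opening of Meldrum's acid with loss of acetone gives the malonic half-ester directly under neutral conditions that leave the ketone, the chromene and the stereocentre untouched.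

**Step 7**
Reactants: 11 3-{[(2R)-6-acetyl-8-methoxy-2-methyl-2H-chromen-2-yl]methoxy}-3-oxopropanoic acid; 12 vanillin (4-hydroxy-3-methoxybenzaldehyde)
Product: 15 [(2R)-6-acetyl-8-methoxy-2-methyl-2H-chromen-2-yl]methyl (2E)-3-(4-hydroxy-3-methoxyphenyl)prop-2-enoate (CNP0168033.1), via aldol adduct 13 (not isolated), via arylidenemalonate half-ester 14 (not isolated)
Conditions: vanillin (1.3 equiv), piperidine (0.2 equiv), pyridine, 65 °C
Reagents that add atoms: vanillin (compound 12), COc1cc(C=O)ccc1O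
Why: Knoevenagel–Doebner condensation, in which the malonate C–H (far more acidic than the aryl methyl ketone) adds to the aldehyde in an amine-catalysed intermolecular aldol-type reaction, and dehydration then decarboxylation in pyridine give the thermodynamically favoured E-cinnamate with the free phenol tolerated and the remote quaternary centre unaffected.

**Compound list**
1 | acetovanillone, 1-(4-hydroxy-3-methoxyphenyl)ethan-1-one | CC(=O)c1ccc(O)c(OC)c1 | starting material
2 | allyl bromide | C=CCBr | starting material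
3 | 1-[3-methoxy-4-(prop-2-en-1-yloxy)phenyl]ethan-1-one | CC(=O)c1ccc(OCC=C)c(OC)c1 | intermediate
4 | 4-acetyl-2-methoxy-6-(prop-2-en-1-yl)cyclohexa-2,4-dien-1-one (racemic, not isolated) | CC(=O)C1=CC(CC=C)C(=O)C(OC)=C1 | intermediate
5 | 1-[4-hydroxy-3-methoxy-5-(prop-2-en-1-yl)phenyl]ethan-1-one | CC(=O)c1cc(CC=C)c(O)c(OC)c1 | intermediate
6 | 1-{4-hydroxy-3-methoxy-5-[(E)-prop-1-en-1-yl]phenyl}ethan-1-one | C/C=C/c1cc(C(C)=O)cc(OC)c1O | intermediate
7 | racemic isoprene monoepoxide, 2-methyl-2-vinyloxirane | CC1(C=C)CO1 | starting material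
8 | 1-{4-{[(2R)-1-hydroxy-2-methylbut-3-en-2-yl]oxy}-3-methoxy-5-[(E)-prop-1-en-1-yl]phenyl}ethan-1-one | OC[C@@](C)(C=C)Oc1c(OC)cc(C(C)=O)cc1/C=C/C | intermediate
9 | 1-[(2R)-2-(hydroxymethyl)-8-methoxy-2-methyl-2H-chromen-6-yl]ethan-1-one | OC[C@@]1(C)C=Cc2cc(C(C)=O)cc(OC)c2O1 | intermediate
10 | Meldrum's acid, 2,2-dimethyl-1,3-dioxane-4,6-dione | CC1(C)OC(=O)CC(=O)O1 | starting material
11 | 3-{[(2R)-6-acetyl-8-methoxy-2-methyl-2H-chromen-2-yl]methoxy}-3-oxopropanoic acid | OC(=O)CC(=O)OC[C@@]1(C)C=Cc2cc(C(C)=O)cc(OC)c2O1 | intermediate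
12 | vanillin, 4-hydroxy-3-methoxybenzaldehyde | COc1cc(C=O)ccc1O | starting material
13 | 2-({[(2R)-6-acetyl-8-methoxy-2-methyl-2H-chromen-2-yl]methoxy}carbonyl)-3-hydroxy-3-(4-hydroxy-3-methoxyphenyl)propanoic acid (diastereomer mixture at the two new carbons, not isolated) | OC(=O)C(C(O)c1ccc(O)c(OC)c1)C(=O)OC[C@@]1(C)C=Cc2cc(C(C)=O)cc(OC)c2O1 | intermediate
14 | 2-({[(2R)-6-acetyl-8-methoxy-2-methyl-2H-chromen-2-yl]methoxy}carbonyl)-3-(4-hydroxy-3-methoxyphenyl)prop-2-enoic acid (alkene geometry not controlled, not isolated) | OC(=O)C(=Cc1ccc(O)c(OC)c1)C(=O)OC[C@@]1(C)C=Cc2cc(C(C)=O)cc(OC)c2O1 | intermediate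
15 | [(2R)-6-acetyl-8-methoxy-2-methyl-2H-chromen-2-yl]methyl (2E)-3-(4-hydroxy-3-methoxyphenyl)prop-2-enoate | COc1cc(/C=C/C(=O)OC[C@@]2(C)C=Cc3cc(C(C)=O)cc(OC)c3O2)ccc1O | target

**Totals**
Total step count: 7. Longest linear sequence: 7 steps (1 to 15).

**Three steps most likely to fail**

Step 4 (highest risk). Phenol 6 is acidic and carries two ortho substituents. The branched tertiary ether may therefore form slowly or with eroded ee, and zerovalent palladium may re-ionise the product towards the linear isomer. The fallback sets out from 1 and comes back at 9; it makes the chromene as the racemate by the propargyl ether route and resolves it. HC≡CMgBr is added to commercial 1-[(tert-butyldimethylsilyl)oxy]propan-2-one (THF, 0 °C) to give racemic 1-[(tert-butyldimethylsilyl)oxy]-2-methylbut-3-yn-2-ol F1. n-BuLi then ClCO2Me (THF, −78 °C) convert it into racemic 1-[(tert-butyldimethylsilyl)oxy]-2-methylbut-3-yn-2-yl methyl carbonate F2. CuCl2·2H2O (1 mol %) and DBU in MeCN at 0 °C join 1 and F2 to racemic aryl propargyl ether F3. Heating F3 in N,N-diethylaniline at 185 °C triggers the propargyl Claisen rearrangement to allenyl cyclohexadienone F4. This tautomerises to ortho-allenylphenol F5, undergoes a 1,5-hydrogen shift to ortho-quinone methide F6 and closes by 6π-oxa-electrocyclisation to racemic silyl-protected chromene F7. TBAF (THF, 0 °C) frees racemic chromenylmethanol F8. Preparative chiral SFC (amylose tris(3,5-dimethylphenylcarbamate) phase, CO2/MeOH) separates 9 from its (S)-enantiomer F9, which is discarded.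

Step 7. Vanillin is a deactivated aldehyde under amine catalysis. The half-ester can decarboxylate to the acetate before it condenses, and slow Claisen–Schmidt reaction at the acetyl group is conceivable. The fallback sets out from 9, bypasses 11 and comes back at 15; it keeps the same Cα=Cβ disconnection but uses a phosphonate carbanion. 9 is esterified with diethylphosphonoacetic acid (DCC, DMAP, CH2Cl2, rt) to [(2R)-6-acetyl-8-methoxy-2-methyl-2H-chromen-2-yl]methyl 2-(diethoxyphosphoryl)acetate F10. Masamune–Roush Horner–Wadsworth–Emmons olefination with commercial vanillin acetate (LiCl, i-Pr2NEt, MeCN, rt) gives the (E)-configured O-acetyl ferulate ester F11. Brief K2CO3/MeOH at 0 °C removes only the phenolic acetate and gives 15.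

Step 3. The free ortho-phenol can bind the ruthenium hydride, and incomplete isomerisation leaves 5 and 6 as a mixture that is hard to separate. The fallback sets out from 1 and comes back at 6; it installs the propenyl group by cross-coupling instead of Claisen rearrangement and isomerisation. Iodination of 1 with N-iodosuccinimide (cat. TsOH, MeCN, rt) gives 1-(4-hydroxy-3-iodo-5-methoxyphenyl)ethan-1-one F12. Suzuki–Miyaura coupling with (E)-CH3CH=CHBF3K, PdCl2(dppf) (3 mol %) and K2CO3 in THF/H2O at 70 °C gives 6.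

**Further compounds**
F1 | step 4 | racemic 1-[(tert-butyldimethylsilyl)oxy]-2-methylbut-3-yn-2-ol | C#CC(C)(O)CO[Si](C)(C)C(C)(C)C
F2 | step 4 | racemic 1-[(tert-butyldimethylsilyl)oxy]-2-methylbut-3-yn-2-yl methyl carbonate | C#CC(C)(CO[Si](C)(C)C(C)(C)C)OC(=O)OC
F3 | step 4 | racemic 1-[4-({1-[(tert-butyldimethylsilyl)oxy]-2-methylbut-3-yn-2-yl}oxy)-3-methoxyphenyl]ethan-1-one | CC(=O)c1ccc(OC(C)(C#C)CO[Si](C)(C)C(C)(C)C)c(OC)c1
F4 | step 4 | 4-acetyl-6-{4-[(tert-butyldimethylsilyl)oxy]-3-methylbuta-1,2-dien-1-yl}-2-methoxycyclohexa-2,4-dien-1-one | CC(=O)C1=CC(C=C=C(C)CO[Si](C)(C)C(C)(C)C)C(=O)C(OC)=C1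
F5 | step 4 | 1-(3-{4-[(tert-butyldimethylsilyl)oxy]-3-methylbuta-1,2-dien-1-yl}-4-hydroxy-5-methoxyphenyl)ethan-1-one | CC(=O)c1cc(C=C=C(C)CO[Si](C)(C)C(C)(C)C)c(O)c(OC)c1
F6 | step 4 | 4-acetyl-6-{4-[(tert-butyldimethylsilyl)oxy]-3-methylbut-2-en-1-ylidene}-2-methoxycyclohexa-2,4-dien-1-one | CC(=O)C1=CC(=CC=C(C)CO[Si](C)(C)C(C)(C)C)C(=O)C(OC)=C1
F7 | step 4 | racemic 1-(2-{[(tert-butyldimethylsilyl)oxy]methyl}-8-methoxy-2-methyl-2H-chromen-6-yl)ethan-1-one | CC(=O)c1cc2C=CC(C)(CO[Si](C)(C)C(C)(C)C)Oc2c(OC)c1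
F8 | step 4 | racemic 1-[2-(hydroxymethyl)-8-methoxy-2-methyl-2H-chromen-6-yl]ethan-1-one | CC(=O)c1cc2C=CC(C)(CO)Oc2c(OC)c1
F9 | step 4 | 1-[(2S)-2-(hydroxymethyl)-8-methoxy-2-methyl-2H-chromen-6-yl]ethan-1-one | OC[C@]1(C)C=Cc2cc(C(C)=O)cc(OC)c2O1
F10 | step 7 | [(2R)-6-acetyl-8-methoxy-2-methyl-2H-chromen-2-yl]methyl 2-(diethoxyphosphoryl)acetate | CCOP(=O)(OCC)CC(=O)OC[C@@]1(C)C=Cc2cc(C(C)=O)cc(OC)c2O1
F11 | step 7 | [(2R)-6-acetyl-8-methoxy-2-methyl-2H-chromen-2-yl]methyl (2E)-3-(4-acetoxy-3-methoxyphenyl)prop-2-enoate | COc1cc(/C=C/C(=O)OC[C@@]2(C)C=Cc3cc(C(C)=O)cc(OC)c3O2)ccc1OC(C)=O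
F12 | step 3 | 1-(4-hydroxy-3-iodo-5-methoxyphenyl)ethan-1-one | CC(=O)c1cc(I)c(O)c(OC)c1
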